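**Plan**
1. Retrosynthesis first removes the two benzyl groups and a carboxyl group that the ring-forming step leaves on ring D, at the carbon between the hydroxyl-bearing and the bridge-bearing carbons.
2. Ring D is the 3-hydroxyphenyl ring: D1 carries the CH2CH2 bridge to ring C, D3 carries OH, and D2 between them is unsubstituted, the pattern of a decarboxylated 6-alkylsalicylic acid. This makes the key step possible: cutting D1–D2 and D4–D5 gives an acetoacetate unit (D2, D3, D4 plus the carboxyl carbon) and a C3 unit (D1, D6, D5) that is the carbonyl end of a 4-arylbutan-2-one.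
3. The remaining cuts are the diaryl ether bond between the ether oxygen and ring B (Ullmann) and the central C–C bond of the A–B ethylene bridge (Wittig C=C, then saturation).
4. Forward: rings A and B are joined by Wittig olefination and diimide reduction, ring C is attached as raspberry ketone, its methyl ketone is extended to a β-methoxy enone, and ring D is then built de novo as the only ring made in the route. Hydrogenolysis and decarboxylation finish.
5. Stereochemistry: the target has no stereocentre or stereogenic axis, so it is a single achiral compound and no enantiocontrol is needed. The alkene geometries of intermediates are all erased.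

Key step: step 10

**Route**

Step 1
Reactants: 1 3-methoxybenzyl chloride
Product: 2 (3-methoxybenzyl)triphenylphosphonium chloride
Conditions: PPh3, toluene, reflux
Reagents that add atoms: triphenylphosphine, c1ccc(cc1)P(c1ccccc1)c1ccccc1
Why: SN2 quaternisation of triphenylphosphine by a primary benzylic chloride should give the Wittig salt, which precipitates from toluene.

Step 2
Reactants: 3 3-bromo-4-hydroxybenzaldehyde
Product: 4 4-(benzyloxy)-3-bromobenzaldehyde
Conditions: BnBr, K2CO3, DMF, rt
Reagents that add atoms: benzyl bromide, BrCc1ccccc1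
Why: Williamson etherification of the acidic para-formyl phenol installs a benzyl ether that tolerates ylide, diimide, copper, LDA and low-temperature Lewis acid and leaves by hydrogenolysis at the end.

Step 3
Reactants: 2 (3-methoxybenzyl)triphenylphosphonium chloride; 4 4-(benzyloxy)-3-bromobenzaldehyde
Product: 6 1-(benzyloxy)-2-bromo-4-[2-(3-methoxyphenyl)ethenyl]benzene (E/Z mixture), via phosphorus ylide 5 (not isolated)
Conditions: KOtBu, THF, 0 °C; then 4, 0 °C → rt
Reagents that add atoms: none
Why: Wittig olefination of a non-enolisable aryl aldehyde with a semi-stabilised benzylic ylide forms the future A–B bridge, and the E/Z mixture is harmless because the double bond is saturated next.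

Step 4
Reactants: 6 1-(benzyloxy)-2-bromo-4-[2-(3-methoxyphenyl)ethenyl]benzene
Product: 7 1-(benzyloxy)-2-bromo-4-[2-(3-methoxyphenyl)ethyl]benzene
Conditions: TsNHNH2 (excess, in portions), NaOAc, DME/H2O, reflux
Reagents that add atoms: none
Why: Diimide reduction (diimide from thermolysis of tosylhydrazide) transfers H2 concertedly to the stilbene C=C and, unlike Pd/H2, should leave the aryl bromide and the benzyl ether untouched.

Step 5
Reactants: 7 1-(benzyloxy)-2-bromo-4-[2-(3-methoxyphenyl)ethyl]benzene; 8 4-(4-hydroxyphenyl)butan-2-one (raspberry ketone)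
Product: 9 4-(4-{2-(benzyloxy)-5-[2-(3-methoxyphenyl)ethyl]phenoxy}phenyl)butan-2-one
Conditions: CuI (cat.), N,N-dimethylglycine·HCl (cat.), Cs2CO3, 1,4-dioxane, 90 °C
Reagents that add atoms: none
Why: Ligand-accelerated Ullmann diaryl ether synthesis couples the phenoxide of 8 with the ortho-alkoxy aryl bromide under a heterogeneous carbonate base that should be mild enough to spare the methyl ketone.

Step 6
Reactants: 9 4-(4-{2-(benzyloxy)-5-[2-(3-methoxyphenyl)ethyl]phenoxy}phenyl)butan-2-one
Product: 11 (Z)-5-(4-{2-(benzyloxy)-5-[2-(3-methoxyphenyl)ethyl]phenoxy}phenyl)-1-hydroxypent-1-en-3-one (chelated enol of the β-keto aldehyde, used crude), via kinetic lithium enolate 10 (not isolated)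
Conditions: LDA, THF, −78 °C (ketone added to base); HCO2CH2CF3, −78 °C; cold 1 M HCl
Reagents that add atoms: 2,2,2-trifluoroethyl formate, O=COCC(F)(F)F
Why: Kinetic deprotonation with LDA at −78 °C removes a methyl proton rather than the more hindered methylene proton, and crossed Claisen formylation of this enolate by the very reactive trifluoroethyl formate is fast at −78 °C, before the enolate can equilibrate.

Step 7
Reactants: 11 (Z)-5-(4-{2-(benzyloxy)-5-[2-(3-methoxyphenyl)ethyl]phenoxy}phenyl)-1-hydroxypent-1-en-3-one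
Product: 12 (E)-5-(4-{2-(benzyloxy)-5-[2-(3-methoxyphenyl)ethyl]phenoxy}phenyl)-1-methoxypent-1-en-3-one
Conditions: Me2SO4, K2CO3, acetone, rt
Reagents that add atoms: dimethyl sulfate, COS(=O)(=O)OC
Why: O-alkylation of a hydroxymethylene ketone, in which the potassium enolate of the β-keto aldehyde reacts at oxygen with the hard electrophile dimethyl sulfate, should give the vinylogous ester, mainly as the E isomer.

Step 8
Reactants: 13 benzyl acetoacetate
Product: 14 benzyl 3-(trimethylsilyloxy)but-2-enoate (E/Z mixture)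
Conditions: Me3SiCl, NEt3, toluene, rt; filtration under argon
Reagents that add atoms: chlorotrimethylsilane, C[Si](C)(C)Cl
Why: Enol silylation of the β-keto ester with Me3SiCl/NEt3 masks the ketone as a silyl enol ether and leaves the γ-methyl group as the only acidic site.

Step 9
Reactants: 14 benzyl 3-(trimethylsilyloxy)but-2-enoate
Product: 16 (Z)-1-(benzyloxy)-1,3-bis(trimethylsilyloxy)buta-1,3-diene (used crude; geometry at C1=C2 immaterial), via lithium dienolate 15 (not isolated)
Conditions: LDA, THF, −78 °C; Me3SiCl, −78 °C → rt; non-aqueous work-up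
Reagents that add atoms: chlorotrimethylsilane, C[Si](C)(C)Cl
Why: γ-Deprotonation of the vinylogous ester with LDA and O-silylation of the dienolate is the standard preparation of 1,3-bis(silyl enol ethers), the masked dianions of β-keto esters.

Step 10
Reactants: 12 (E)-5-(4-{2-(benzyloxy)-5-[2-(3-methoxyphenyl)ethyl]phenoxy}phenyl)-1-methoxypent-1-en-3-one; 16 (Z)-1-(benzyloxy)-1,3-bis(trimethylsilyloxy)buta-1,3-diene
Product: 19 benzyl 2-[2-(4-{2-(benzyloxy)-5-[2-(3-methoxyphenyl)ethyl]phenoxy}phenyl)ethyl]-6-hydroxybenzoate, via open-chain enedione ester 17 (not isolated), via cyclohexenone aldol 18 (not isolated)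
Conditions: 16 (1.5 equiv), TiCl4 (1.1 equiv), 4 Å MS, CH2Cl2, −78 → 20 °C, quenched with 1 M HCl as soon as 12 is consumed
Reagents that add atoms: none
Why: TiCl4 binds the carbonyl of the vinylogous ester 12, the terminal carbon of 16 (its most nucleophilic site) adds to the β-carbon in a Mukaiyama–Michael step, and methoxide is expelled to give enedione 17 (bond D4–D5). The central carbon of the β-keto ester unit then adds to the former ketone carbonyl in a 6-(enolexo)-exo-trig aldol closure to 18 (bond D1–D2), and loss of water with enolisation aromatises ring D to the salicylate, whose phenol is formed free. The closest known reaction type is the TiCl4-mediated formal [3+3] cyclocondensation of 1,3-bis(silyl enol ethers) with 3-alkoxy- or 3-silyloxy-enones, which gives 6-alkylsalicylates. No stereocentre is formed. The step needs the terminal carbon to attack the β-carbon and not the ketone, which the unhindered oxygen-activated β-CH position secures against a ketone flanked by a CH2CH2Ar chain, and it needs the electron-rich rings A–C to stay untouched, which the far higher nucleophilicity of the diene at low temperature secures. Should the union occur in the opposite sense, the 4-substituted salicylate would be carried by steps 11 and 12 to the same target, so only the 1,3-relation of OH and bridge has to be right.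

Step 11
Reactants: 19 benzyl 2-[2-(4-{2-(benzyloxy)-5-[2-(3-methoxyphenyl)ethyl]phenoxy}phenyl)ethyl]-6-hydroxybenzoate
Product: 20 2-hydroxy-6-[2-(4-{2-hydroxy-5-[2-(3-methoxyphenyl)ethyl]phenoxy}phenyl)ethyl]benzoic acid
Conditions: H2 (1 atm), 10% Pd/C, EtOAc–MeOH, rt
Reagents that add atoms: none
Why: Catalytic hydrogenolysis cleaves both benzylic C–O bonds (benzyl ester and aryl benzyl ether) in one operation, while the aryl methyl ether, the diaryl ether and the saturated bridges are inert.

Step 12
Reactants: 20 2-hydroxy-6-[2-(4-{2-hydroxy-5-[2-(3-methoxyphenyl)ethyl]phenoxy}phenyl)ethyl]benzoic acid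
Product: 21 2-{4-[2-(3-hydroxyphenyl)ethyl]phenoxy}-4-[2-(3-methoxyphenyl)ethyl]phenol (target)
Conditions: quinoline, Cu powder (cat.), 190 °C, Ar; acid wash
Reagents that add atoms: none
Why: Thermal protodecarboxylation of an ortho-hydroxybenzoic acid proceeds through ipso-protonation of its keto tautomer (a β-keto acid) and is eased by the flanking 6-alkyl group, as in the conversion of 6-alkylsalicylic acids into 3-alkylphenols.

**Compound list**
1 | 3-methoxybenzyl chloride | COc1cccc(CCl)c1 | starting material
2 | (3-methoxybenzyl)triphenylphosphonium chloride | COc1cccc(C[P+](c2ccccc2)(c2ccccc2)c2ccccc2)c1.[Cl-] | intermediate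
3 | 3-bromo-4-hydroxybenzaldehyde | O=Cc1ccc(O)c(Br)c1 | starting material
4 | 4-(benzyloxy)-3-bromobenzaldehyde | O=Cc1ccc(OCc2ccccc2)c(Br)c1 | intermediate
5 | (3-methoxybenzylidene)triphenylphosphorane | COc1cccc(C=P(c2ccccc2)(c2ccccc2)c2ccccc2)c1 | intermediate
6 | 1-(benzyloxy)-2-bromo-4-[2-(3-methoxyphenyl)ethenyl]benzene (E/Z mixture) | COc1cccc(C=Cc2ccc(OCc3ccccc3)c(Br)c2)c1 | intermediate
7 | 1-(benzyloxy)-2-bromo-4-[2-(3-methoxyphenyl)ethyl]benzene | COc1cccc(CCc2ccc(OCc3ccccc3)c(Br)c2)c1 | intermediate
8 | 4-(4-hydroxyphenyl)butan-2-one (raspberry ketone) | CC(=O)CCc1ccc(O)cc1 | starting material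
9 | 4-(4-{2-(benzyloxy)-5-[2-(3-methoxyphenyl)ethyl]phenoxy}phenyl)butan-2-one | CC(=O)CCc1ccc(Oc2cc(CCc3cccc(OC)c3)ccc2OCc2ccccc2)cc1 | intermediate
10 | lithium 4-(4-{2-(benzyloxy)-5-[2-(3-methoxyphenyl)ethyl]phenoxy}phenyl)but-1-en-2-olate | C=C(O[Li])CCc1ccc(Oc2cc(CCc3cccc(OC)c3)ccc2OCc2ccccc2)cc1 | intermediate
11 | (Z)-5-(4-{2-(benzyloxy)-5-[2-(3-methoxyphenyl)ethyl]phenoxy}phenyl)-1-hydroxypent-1-en-3-one | O/C=C\C(=O)CCc1ccc(Oc2cc(CCc3cccc(OC)c3)ccc2OCc2ccccc2)cc1 | intermediate
12 | (E)-5-(4-{2-(benzyloxy)-5-[2-(3-methoxyphenyl)ethyl]phenoxy}phenyl)-1-methoxypent-1-en-3-one | CO/C=C/C(=O)CCc1ccc(Oc2cc(CCc3cccc(OC)c3)ccc2OCc2ccccc2)cc1 | intermediate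
13 | benzyl acetoacetate (benzyl 3-oxobutanoate) | CC(=O)CC(=O)OCc1ccccc1 | starting material
14 | benzyl 3-(trimethylsilyloxy)but-2-enoate (E/Z mixture) | CC(O[Si](C)(C)C)=CC(=O)OCc1ccccc1 | intermediate
15 | lithium 1-(benzyloxy)-3-(trimethylsilyloxy)buta-1,3-dien-1-olate | C=C(O[Si](C)(C)C)C=C(O[Li])OCc1ccccc1 | intermediate
16 | (Z)-1-(benzyloxy)-1,3-bis(trimethylsilyloxy)buta-1,3-diene | C=C(O[Si](C)(C)C)/C=C(\O[Si](C)(C)C)OCc1ccccc1 | intermediate
17 | benzyl 9-(4-{2-(benzyloxy)-5-[2-(3-methoxyphenyl)ethyl]phenoxy}phenyl)-3,7-dioxonon-5-enoate | O=C(CC(=O)CC=CC(=O)CCc1ccc(Oc2cc(CCc3cccc(OC)c3)ccc2OCc2ccccc2)cc1)OCc1ccccc1 | intermediate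
18 | benzyl 2-[2-(4-{2-(benzyloxy)-5-[2-(3-methoxyphenyl)ethyl]phenoxy}phenyl)ethyl]-2-hydroxy-6-oxocyclohex-3-ene-1-carboxylate | O=C(OCc1ccccc1)C1C(=O)CC=CC1(O)CCc1ccc(Oc2cc(CCc3cccc(OC)c3)ccc2OCc2ccccc2)cc1 | intermediate
19 | benzyl 2-[2-(4-{2-(benzyloxy)-5-[2-(3-methoxyphenyl)ethyl]phenoxy}phenyl)ethyl]-6-hydroxybenzoate | O=C(OCc1ccccc1)c1c(O)cccc1CCc1ccc(Oc2cc(CCc3cccc(OC)c3)ccc2OCc2ccccc2)cc1 | intermediate
20 | 2-hydroxy-6-[2-(4-{2-hydroxy-5-[2-(3-methoxyphenyl)ethyl]phenoxy}phenyl)ethyl]benzoic acid | O=C(O)c1c(O)cccc1CCc1ccc(Oc2cc(CCc3cccc(OC)c3)ccc2O)cc1 | intermediate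
21 | 2-{4-[2-(3-hydroxyphenyl)ethyl]phenoxy}-4-[2-(3-methoxyphenyl)ethyl]phenol | COc1cccc(CCc2ccc(O)c(Oc3ccc(CCc4cccc(O)c4)cc3)c2)c1 | target

**Count**
Total steps: 12. Longest linear sequence: 9 steps (1 → 2 → 6 → 7 → 9 → 11 → 12 → 19 → 20 → 21, i.e. steps 1, 3, 4, 5, 6, 7, 10, 11, 12). The diene branch (steps 8, 9) and step 2 are convergent.

**Steps most likely to fail**

Step 10. While the mixture warms, the Lewis acid may cleave the ring-B benzyl ether, after which the freed benzyl cation alkylates the electron-rich rings. The titanium-bound enone may also be consumed by self-condensation before the diene has added. The fallback sets out from 12 and returns at 19. Methanol is added across the enol ether of 12 (MeOH, cat. NaOMe, rt) to give the β-keto dimethyl acetal 5-(4-{2-(benzyloxy)-5-[2-(3-methoxyphenyl)ethyl]phenoxy}phenyl)-1,1-dimethoxypentan-3-one F1. F1 and 16 are then combined with TiCl4 in CH2Cl2 at −78 °C. There the acetal ionises to an oxocarbenium ion, so the first C–C bond is made by a Mukaiyama-type acetal alkylation at the terminal carbon of the diene, at a temperature well below that at which benzyl ethers are attacked. The same aldol closure, with loss of water and methanol on brief warming, should lead to 19.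

Step 6. Proton transfer between the enolate and ketone not yet deprotonated may erode kinetic control, so that formylation also occurs at the methylene group. The β-keto aldehyde may also self-condense while it is concentrated. The fallback sets out from 7, returns at 12 and bypasses steps 5–7. Bromide 7 is coupled under the copper conditions of step 5 with commercial methyl 3-(4-hydroxyphenyl)propanoate (COC(=O)CCc1ccc(O)cc1) to give methyl 3-(4-{2-(benzyloxy)-5-[2-(3-methoxyphenyl)ethyl]phenoxy}phenyl)propanoate F2. The ester is converted with MeNH(OMe)·HCl and i-PrMgCl (THF, −20 °C) into the Weinreb amide 3-(4-{2-(benzyloxy)-5-[2-(3-methoxyphenyl)ethyl]phenoxy}phenyl)-N-methoxy-N-methylpropanamide F3. Ethynylmagnesium bromide (THF, 0 °C) then gives the ynone 5-(4-{2-(benzyloxy)-5-[2-(3-methoxyphenyl)ethyl]phenoxy}phenyl)pent-1-yn-3-one F4. DABCO-catalysed conjugate addition of methanol to the ynone should give the (E)-β-methoxy enone 12. The chain end is fixed by the acyl carbon, so no enolate regiochemistry is involved.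

Step 5. At 90 °C under carbonate the methyl ketone may undergo aldol self-condensation, and slow reaction of the hindered, electron-rich ortho-benzyloxy bromide may give way to protodebromination. The fallback sets out from 7 and returns at 9. Bromine–lithium exchange (n-BuLi, THF, −78 °C), trapping with B(OiPr)3 and acidic work-up give {2-(benzyloxy)-5-[2-(3-methoxyphenyl)ethyl]phenyl}boronic acid F5. Chan–Lam coupling of this acid with 8 (Cu(OAc)2, pyridine, 4 Å MS, CH2Cl2, air, rt) forms the same diaryl ether 9 at room temperature with an amine base, conditions under which the ketone should not enolise.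

**Further compounds**
F1 | step 10 | 5-(4-{2-(benzyloxy)-5-[2-(3-methoxyphenyl)ethyl]phenoxy}phenyl)-1,1-dimethoxypentan-3-one | COC(OC)CC(=O)CCc1ccc(Oc2cc(CCc3cccc(OC)c3)ccc2OCc2ccccc2)cc1
F2 | step 6 | methyl 3-(4-{2-(benzyloxy)-5-[2-(3-methoxyphenyl)ethyl]phenoxy}phenyl)propanoate | COC(=O)CCc1ccc(Oc2cc(CCc3cccc(OC)c3)ccc2OCc2ccccc2)cc1
F3 | step 6 | 3-(4-{2-(benzyloxy)-5-[2-(3-methoxyphenyl)ethyl]phenoxy}phenyl)-N-methoxy-N-methylpropanamide | CON(C)C(=O)CCc1ccc(Oc2cc(CCc3cccc(OC)c3)ccc2OCc2ccccc2)cc1
F4 | step 6 | 5-(4-{2-(benzyloxy)-5-[2-(3-methoxyphenyl)ethyl]phenoxy}phenyl)pent-1-yn-3-one | C#CC(=O)CCc1ccc(Oc2cc(CCc3cccc(OC)c3)ccc2OCc2ccccc2)cc1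
F5 | step 5 | {2-(benzyloxy)-5-[2-(3-methoxyphenyl)ethyl]phenyl}boronic acid | OB(O)c1cc(CCc2cccc(OC)c2)ccc1OCc1ccccc1
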